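**Retrosynthetic overview**

1. Chain: C11=C12 comes from a Wittig reaction of a ring-bearing C15 dienal with a C12 ester phosphonium salt (made from the C10 trienedial); C7=C8 comes from a Horner–Wadsworth–Emmons reaction on a ring carbaldehyde.
2. Ring: the only carbocycle (C1–C6) is closed last, by an Ireland–Claisen ring contraction of a δ-lactone; this makes the C1–C6 bond and opens the temporary lactone ring in the same step.
3. Enabling feature: C6 carries an oxygen and the carbon C7 and sits between the gem-dimethyl carbon C1 and C5, while the ring methylene C3 is 1,4 to C6 through C5–C4. Tying the C7 carboxyl to an oxygen on C3 makes C6=C7–O–C3–C2=C1 a 1,5-diene whose ends are exactly C6 and C1.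
4. The lactone comes from 3-methylbut-2-enal and a senecioate dienolate (asymmetric vinylogous aldol sets C3). C3 then directs the C5 oxygen (conjugate borylation/oxidation) and the C6 configuration ([3,3] shift), and is erased as the C2=C3 double bond, which is hydrogenated.
5. Order of ring formation: temporary tetrahydropyranone ring (step 2), then the cyclohexane ring (step 6); no ring is formed afterwards.

Key step: step 6

Assumption: atoms are called by carotenoid numbering (C1 gem-dimethyl carbon, C5 and C6 carbinol carbons, C7–C15 and C15′–C10′ chain), and the (S)-ligand of step 2 is taken to give the (6S)-lactone; if the sense of induction is the opposite, the (R)-ligand is used.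

**Route**

Step 1
Reactants: 1 ethyl 3-methylbut-2-enoate
Product: 2 [(1-ethoxy-3-methylbuta-1,3-dien-1-yl)oxy]trimethylsilane
Conditions: LiN(iPr)2, THF, −78 °C; then Me3SiCl, −78 °C to rt
Reagents that add atoms: chlorotrimethylsilane, C[Si](C)(C)Cl
Why: Kinetic γ-deprotonation of the β,β-dimethylacrylate and O-silylation of the extended enolate (silyl dienol ether formation) give the vinylogous nucleophile; no stereocenter is formed.

Step 2
Reactants: 2 [(1-ethoxy-3-methylbuta-1,3-dien-1-yl)oxy]trimethylsilane; 3 3-methylbut-2-enal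
Product: 5 (6S)-4-methyl-6-(2-methylprop-1-en-1-yl)-5,6-dihydro-2H-pyran-2-one, via silyl aldol ether 4 (not isolated)
Conditions: Cu(OTf)2 (10 mol %), (S)-Tol-BINAP (11 mol %), Bu4N[Ph3SiF2] (20 mol %), THF, 0 °C to rt
Reagents that add atoms: none
Why: Catalytic asymmetric vinylogous Mukaiyama aldol reaction: a chiral monovalent copper fluoride–Tol-BINAP complex formed in the flask turns 2 into a copper dienolate that adds through its γ-carbon to one face of the aldehyde (ligand control sets the carbinol center, 6S), and the (2Z)-configured adduct 4 should close to the lactone in the flask with loss of ethoxytrimethylsilane.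

Step 3
Reactants: 5 (6S)-4-methyl-6-(2-methylprop-1-en-1-yl)-5,6-dihydro-2H-pyran-2-one
Product: 7 (4R,6S)-4-hydroxy-4-methyl-6-(2-methylprop-1-en-1-yl)tetrahydro-2H-pyran-2-one, via boronate 6 (not isolated)
Conditions: B2pin2, CuCl (5 mol %), DPEphos (5 mol %), NaOtBu (10 mol %), MeOH (2 equiv), THF, rt; then NaBO3·4H2O, THF/H2O, rt
Reagents that add atoms: bis(pinacolato)diboron, CC1(C)OB(OC1(C)C)B1OC(C)(C)C(C)(C)O1; sodium perborate (used as the tetrahydrate), [Na+].[O-]OB=O
Why: Copper-catalysed conjugate borylation followed by oxidation of the C–B bond with retention: the boryl copper species should add to C4 of the half-chair lactone anti to the pseudo-equatorial C6 substituent, so that the tertiary oxygen ends trans to the alkenyl group (4R; the change of descriptor from 6 to 7 is only a change of priorities).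

Step 4
Reactants: 7 (4R,6S)-4-hydroxy-4-methyl-6-(2-methylprop-1-en-1-yl)tetrahydro-2H-pyran-2-one
Product: 8 (3RS,4R,6S)-3,4-dihydroxy-4-methyl-6-(2-methylprop-1-en-1-yl)tetrahydro-2H-pyran-2-one
Conditions: KN(SiMe3)2 (2.3 equiv), THF, −78 °C; 2-(phenylsulfonyl)-3-phenyloxaziridine, −78 °C; AcOH
Reagents that add atoms: 2-(phenylsulfonyl)-3-phenyloxaziridine, O=S(=O)(c1ccccc1)N1OC1c1ccccc1
Why: Enolate oxidation with an N-sulfonyloxaziridine on the alkoxide–enolate dianion, in which the β-oxido group cannot leave; the new C3 center forms as a mixture of epimers, which is of no consequence because this carbon becomes trigonal again in step 6.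

Step 5
Reactants: 8 (3RS,4R,6S)-3,4-dihydroxy-4-methyl-6-(2-methylprop-1-en-1-yl)tetrahydro-2H-pyran-2-one
Product: 9 (3RS,4R,6S)-4-methyl-6-(2-methylprop-1-en-1-yl)-3,4-bis[(triethylsilyl)oxy]tetrahydro-2H-pyran-2-one
Conditions: Et3SiOTf (2.5 equiv), 2,6-lutidine, CH2Cl2, 0 °C to rt
Reagents that add atoms: triethylsilyl trifluoromethanesulfonate, CC[Si](CC)(CC)OS(=O)(=O)C(F)(F)F
Why: Silylation of the secondary and the tertiary hydroxyl with a silyl triflate (silyl ether formation) leaves C3–H as the only acidic position for step 6 and touches no stereocenter.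

Step 6
Reactants: 9 (3RS,4R,6S)-4-methyl-6-(2-methylprop-1-en-1-yl)-3,4-bis[(triethylsilyl)oxy]tetrahydro-2H-pyran-2-one
Product: 12 (1R,6R)-2,2,6-trimethyl-1,6-bis[(triethylsilyl)oxy]cyclohex-3-ene-1-carboxylic acid, via silyl ketene acetal 10 (not isolated), via trimethylsilyl ester 11 (not isolated)
Conditions: Me3SiCl/Et3N, LiN(iPr)2, THF, −78 °C; then toluene, 110 °C; then H2O/THF, rt
Reagents that add atoms: chlorotrimethylsilane, C[Si](C)(C)Cl
Why: Ireland–Claisen rearrangement run as a ring contraction: LiN(iPr)2 in the presence of Me3SiCl traps the lactone enolate at once as the cyclic silyl ketene acetal 10, whose C6=C7–O–C3–C2=C1 array (carotenoid numbering) undergoes a concerted suprafacial [3,3] shift on heating. The closest known reaction type is the ester-enolate Claisen ring contraction of 6-alkenyl δ-lactones to cyclohexenecarboxylic acids (and of 6-alkenyl-1,4-dioxan-2-ones to dihydropyrans). Ring closure: the six-membered carbocycle C1–C6 is closed by the new C1–C6 σ-bond through a boat-like bicyclo[2.2.2] transition state enforced by the lactone tether, while the C3–O bond of the temporary ring breaks and leaves the C2=C3 double bond and the C7 carboxyl. The new stereocenter C6 is controlled by the C3 carbinol center, because the 2-methylpropenyl group can reach the ketene acetal only on its own face, which is also the face of the C5 methyl group; the C7 carboxyl is therefore left cis to O5, O5 and O6 end up trans, and C3 becomes trigonal (traceless chirality transfer), while C5 is not touched. The step needs O-silylation to outrun E1cB loss of the C5 silyloxy group (secured by the in situ quench at −78 °C and by the single acidic α-hydrogen), and it must join two fully substituted carbons, which the intramolecular and strongly exergonic shift and the absence of any competing [3,3] array should secure.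

Step 7
Reactants: 12 (1R,6R)-2,2,6-trimethyl-1,6-bis[(triethylsilyl)oxy]cyclohex-3-ene-1-carboxylic acid
Product: 13 methyl (1R,6R)-2,2,6-trimethyl-1,6-bis[(triethylsilyl)oxy]cyclohex-3-ene-1-carboxylate
Conditions: MeI, K2CO3, DMF, rt
Reagents that add atoms: iodomethane, CI
Why: SN2 O-alkylation of the carboxylate by iodomethane (esterification) is not slowed by the hindrance at the carboxyl carbon and leaves both stereocenters untouched.

Step 8
Reactants: 13 methyl (1R,6R)-2,2,6-trimethyl-1,6-bis[(triethylsilyl)oxy]cyclohex-3-ene-1-carboxylate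
Product: 14 methyl (1R,2R)-2,6,6-trimethyl-1,2-bis[(triethylsilyl)oxy]cyclohexane-1-carboxylate
Conditions: H2 (1 atm), 10% Pd/C, EtOAc, rt
Reagents that add atoms: none
Why: Heterogeneous catalytic hydrogenation should saturate the isolated cis-disubstituted C3=C4 ring double bond, the only reducible group, and so converts the carbocycle into the cyclohexane of the target without touching a stereocenter.

Step 9
Reactants: 14 methyl (1R,2R)-2,6,6-trimethyl-1,2-bis[(triethylsilyl)oxy]cyclohexane-1-carboxylate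
Product: 15 (1R,2R)-2,6,6-trimethyl-1,2-bis[(triethylsilyl)oxy]cyclohexane-1-carbaldehyde
Conditions: iBu2AlH (DIBAL-H), CH2Cl2, −78 °C; aqueous potassium sodium tartrate
Reagents that add atoms: none
Why: Partial ester reduction with iBu2AlH at −78 °C: the tetrahedral aluminium hemiacetal, held by the neighbouring silyloxy oxygen and by steric shielding, should survive until work-up and give the non-enolisable aldehyde.

Step 10
Reactants: 15 (1R,2R)-2,6,6-trimethyl-1,2-bis[(triethylsilyl)oxy]cyclohexane-1-carbaldehyde; 16 diethyl [(2E)-3-cyano-2-methylprop-2-en-1-yl]phosphonate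
Product: 17 (2E,4E)-3-methyl-5-{(1R,2R)-2,6,6-trimethyl-1,2-bis[(triethylsilyl)oxy]cyclohexyl}penta-2,4-dienenitrile
Conditions: NaH, THF, 0 °C; then 15, 0 °C to rt
Reagents that add atoms: none
Why: Horner–Wadsworth–Emmons olefination with the allylic phosphonate carbanion should form C7=C8 with E geometry by way of the more stable anti adduct and keep the 2E geometry of the reagent (a minor 2Z isomer would be removed by chromatography); the aldehyde has no α-hydrogen, so the ring stereocenters cannot epimerise.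

Step 11
Reactants: 17 (2E,4E)-3-methyl-5-{(1R,2R)-2,6,6-trimethyl-1,2-bis[(triethylsilyl)oxy]cyclohexyl}penta-2,4-dienenitrile
Product: 19 (2E,4E)-3-methyl-5-{(1R,2R)-2,6,6-trimethyl-1,2-bis[(triethylsilyl)oxy]cyclohexyl}penta-2,4-dienal, via aldimine 18 (not isolated)
Conditions: iBu2AlH (DIBAL-H), toluene, −78 °C; then wet SiO2, 0 °C
Reagents that add atoms: water, O
Why: Nitrile reduction with iBu2AlH stops at the N-aluminated aldimine, which wet silica hydrolyses to the dienal, the usual nitrile-to-aldehyde conversion of retinoid chemistry.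

Step 12
Reactants: 20 (2E,4E,6E)-2,7-dimethylocta-2,4,6-trienedial; 21 ethyl (triphenyl-λ5-phosphanylidene)acetate
Product: 22 ethyl (2E,4E,6E,8E)-4,9-dimethyl-10-oxodeca-2,4,6,8-tetraenoate
Conditions: CH2Cl2, rt (20 in excess)
Reagents that add atoms: none
Why: Wittig olefination with a stabilised ylide is E-selective, and with the symmetric dialdehyde in excess it should stop after one carbonyl group (unchanged 20 is recovered).

Step 13
Reactants: 22 ethyl (2E,4E,6E,8E)-4,9-dimethyl-10-oxodeca-2,4,6,8-tetraenoate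
Product: 23 ethyl (2E,4E,6E,8E)-10-hydroxy-4,9-dimethyldeca-2,4,6,8-tetraenoate
Conditions: NaBH4, EtOH, 0 °C
Reagents that add atoms: none
Why: Chemoselective 1,2-reduction of the aldehyde by NaBH4 leaves the conjugated ester and the tetraene untouched.

Step 14
Reactants: 23 ethyl (2E,4E,6E,8E)-10-hydroxy-4,9-dimethyldeca-2,4,6,8-tetraenoate
Product: 25 [(2E,4E,6E,8E)-10-ethoxy-2,7-dimethyl-10-oxodeca-2,4,6,8-tetraen-1-yl]triphenylphosphonium bromide, via allylic bromide 24 (not isolated)
Conditions: CBr4, PPh3 (2.2 equiv), CH2Cl2, 0 °C to rt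
Reagents that add atoms: carbon tetrabromide, BrC(Br)(Br)Br; triphenylphosphine, c1ccc(cc1)P(c1ccccc1)c1ccccc1
Why: Appel bromination of the primary allylic alcohol and SN2 quaternisation of the resulting allylic bromide by the second equivalent of PPh3 give the phosphonium salt in one flask.

Step 15
Reactants: 19 (2E,4E)-3-methyl-5-{(1R,2R)-2,6,6-trimethyl-1,2-bis[(triethylsilyl)oxy]cyclohexyl}penta-2,4-dienal; 25 [(2E,4E,6E,8E)-10-ethoxy-2,7-dimethyl-10-oxodeca-2,4,6,8-tetraen-1-yl]triphenylphosphonium bromide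
Product: 27 ethyl (2E,4E,6E,8E,10E,12E,14E)-4,9,13-trimethyl-15-{(1R,2R)-2,6,6-trimethyl-1,2-bis[(triethylsilyl)oxy]cyclohexyl}pentadeca-2,4,6,8,10,12,14-heptaenoate, via ylide 26 (not isolated)
Conditions: LiN(SiMe3)2, THF, −78 °C; then 19, −78 °C to rt; then I2 (cat.), CH2Cl2, daylight, rt
Reagents that add atoms: none
Why: Wittig olefination of the dienal with the polyenyl ylide forms C11=C12, and iodine-catalysed equilibration should convert the 11Z portion into the thermodynamically preferred all-E heptaene, as is usual for carotenoid polyenes.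

Step 16
Reactants: 27 ethyl (2E,4E,6E,8E,10E,12E,14E)-4,9,13-trimethyl-15-{(1R,2R)-2,6,6-trimethyl-1,2-bis[(triethylsilyl)oxy]cyclohexyl}pentadeca-2,4,6,8,10,12,14-heptaenoate
Product: 28 ethyl (2E,4E,6E,8E,10E,12E,14E)-15-[(1R,2R)-1,2-dihydroxy-2,6,6-trimethylcyclohexyl]-4,9,13-trimethylpentadeca-2,4,6,8,10,12,14-heptaenoate
Conditions: Bu4NF, THF, 0 °C to rt, dark, argon
Reagents that add atoms: none
Why: Fluoride-induced cleavage of both triethylsilyl ethers (Si–F bond formation) frees the tertiary diol under non-acidic conditions that spare the tertiary allylic alcohol and the polyene.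

Step 17
Reactants: 28 ethyl (2E,4E,6E,8E,10E,12E,14E)-15-[(1R,2R)-1,2-dihydroxy-2,6,6-trimethylcyclohexyl]-4,9,13-trimethylpentadeca-2,4,6,8,10,12,14-heptaenoate
Product: 29 (2E,4E,6E,8E,10E,12E,14E)-15-[(1R,2R)-1,2-dihydroxy-2,6,6-trimethylcyclohexyl]-4,9,13-trimethylpentadeca-2,4,6,8,10,12,14-heptaenoic acid
Conditions: LiOH, THF/MeOH/H2O, rt; then 1 M HCl to pH 4, 0 °C
Reagents that add atoms: lithium hydroxide, [Li+].[OH-]
Why: Saponification of the ethyl ester and careful acidification give the acid without touching a stereocenter or a double bond.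

**Compound list**

1 | ethyl 3-methylbut-2-enoate | CCOC(=O)C=C(C)C | starting material
2 | [(1-ethoxy-3-methylbuta-1,3-dien-1-yl)oxy]trimethylsilane | CCOC(=CC(C)=C)O[Si](C)(C)C | intermediate
3 | 3-methylbut-2-enal | CC(C)=CC=O | starting material
4 | ethyl (2Z,5S)-3,7-dimethyl-5-[(trimethylsilyl)oxy]octa-2,6-dienoate | CCOC(=O)/C=C(/C)C[C@H](O[Si](C)(C)C)C=C(C)C | intermediate
5 | (6S)-4-methyl-6-(2-methylprop-1-en-1-yl)-5,6-dihydro-2H-pyran-2-one | CC1=CC(=O)O[C@H](C=C(C)C)C1 | intermediate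
6 | (4S,6S)-4-methyl-6-(2-methylprop-1-en-1-yl)-4-(4,4,5,5-tetramethyl-1,3,2-dioxaborolan-2-yl)tetrahydro-2H-pyran-2-one | O=C1C[C@](C)(B2OC(C)(C)C(C)(C)O2)C[C@@H](C=C(C)C)O1 | intermediate
7 | (4R,6S)-4-hydroxy-4-methyl-6-(2-methylprop-1-en-1-yl)tetrahydro-2H-pyran-2-one | O=C1C[C@](C)(O)C[C@@H](C=C(C)C)O1 | intermediate
8 | (3RS,4R,6S)-3,4-dihydroxy-4-methyl-6-(2-methylprop-1-en-1-yl)tetrahydro-2H-pyran-2-one | O=C1C(O)[C@](C)(O)C[C@@H](C=C(C)C)O1 | intermediate
9 | (3RS,4R,6S)-4-methyl-6-(2-methylprop-1-en-1-yl)-3,4-bis[(triethylsilyl)oxy]tetrahydro-2H-pyran-2-one | O=C1C(O[Si](CC)(CC)CC)[C@](C)(O[Si](CC)(CC)CC)C[C@@H](C=C(C)C)O1 | intermediate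
10 | (2S,4R)-4-methyl-2-(2-methylprop-1-en-1-yl)-4,5-bis[(triethylsilyl)oxy]-6-[(trimethylsilyl)oxy]-3,4-dihydro-2H-pyran | C[Si](C)(C)OC1=C(O[Si](CC)(CC)CC)[C@](C)(O[Si](CC)(CC)CC)C[C@@H](C=C(C)C)O1 | intermediate
11 | trimethylsilyl (1R,6R)-2,2,6-trimethyl-1,6-bis[(triethylsilyl)oxy]cyclohex-3-ene-1-carboxylate | C[Si](C)(C)OC(=O)[C@@]1(O[Si](CC)(CC)CC)C(C)(C)C=CC[C@@]1(C)O[Si](CC)(CC)CC | intermediate
12 | (1R,6R)-2,2,6-trimethyl-1,6-bis[(triethylsilyl)oxy]cyclohex-3-ene-1-carboxylic acid | OC(=O)[C@@]1(O[Si](CC)(CC)CC)C(C)(C)C=CC[C@@]1(C)O[Si](CC)(CC)CC | intermediate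
13 | methyl (1R,6R)-2,2,6-trimethyl-1,6-bis[(triethylsilyl)oxy]cyclohex-3-ene-1-carboxylate | COC(=O)[C@@]1(O[Si](CC)(CC)CC)C(C)(C)C=CC[C@@]1(C)O[Si](CC)(CC)CC | intermediate
14 | methyl (1R,2R)-2,6,6-trimethyl-1,2-bis[(triethylsilyl)oxy]cyclohexane-1-carboxylate | COC(=O)[C@@]1(O[Si](CC)(CC)CC)C(C)(C)CCC[C@@]1(C)O[Si](CC)(CC)CC | intermediate
15 | (1R,2R)-2,6,6-trimethyl-1,2-bis[(triethylsilyl)oxy]cyclohexane-1-carbaldehyde | O=C[C@@]1(O[Si](CC)(CC)CC)C(C)(C)CCC[C@@]1(C)O[Si](CC)(CC)CC | intermediate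
16 | diethyl [(2E)-3-cyano-2-methylprop-2-en-1-yl]phosphonate | CCOP(=O)(C/C(C)=C/C#N)OCC | starting material
17 | (2E,4E)-3-methyl-5-{(1R,2R)-2,6,6-trimethyl-1,2-bis[(triethylsilyl)oxy]cyclohexyl}penta-2,4-dienenitrile | N#C/C=C(C)/C=C/[C@@]1(O[Si](CC)(CC)CC)C(C)(C)CCC[C@@]1(C)O[Si](CC)(CC)CC | intermediate
18 | (2E,4E)-3-methyl-5-{(1R,2R)-2,6,6-trimethyl-1,2-bis[(triethylsilyl)oxy]cyclohexyl}penta-2,4-dien-1-imine | N=C/C=C(C)/C=C/[C@@]1(O[Si](CC)(CC)CC)C(C)(C)CCC[C@@]1(C)O[Si](CC)(CC)CC | intermediate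
19 | (2E,4E)-3-methyl-5-{(1R,2R)-2,6,6-trimethyl-1,2-bis[(triethylsilyl)oxy]cyclohexyl}penta-2,4-dienal | O=C/C=C(C)/C=C/[C@@]1(O[Si](CC)(CC)CC)C(C)(C)CCC[C@@]1(C)O[Si](CC)(CC)CC | intermediate
20 | (2E,4E,6E)-2,7-dimethylocta-2,4,6-trienedial | O=C/C(C)=C/C=C/C=C(C)/C=O | starting material
21 | ethyl (triphenyl-λ5-phosphanylidene)acetate | CCOC(=O)C=P(c1ccccc1)(c1ccccc1)c1ccccc1 | starting material
22 | ethyl (2E,4E,6E,8E)-4,9-dimethyl-10-oxodeca-2,4,6,8-tetraenoate | CCOC(=O)/C=C/C(C)=C/C=C/C=C(C)/C=O | intermediate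
23 | ethyl (2E,4E,6E,8E)-10-hydroxy-4,9-dimethyldeca-2,4,6,8-tetraenoate | CCOC(=O)/C=C/C(C)=C/C=C/C=C(C)/CO | intermediate
24 | ethyl (2E,4E,6E,8E)-10-bromo-4,9-dimethyldeca-2,4,6,8-tetraenoate | CCOC(=O)/C=C/C(C)=C/C=C/C=C(C)/CBr | intermediate
25 | [(2E,4E,6E,8E)-10-ethoxy-2,7-dimethyl-10-oxodeca-2,4,6,8-tetraen-1-yl]triphenylphosphonium bromide | CCOC(=O)/C=C/C(C)=C/C=C/C=C(C)/C[P+](c1ccccc1)(c1ccccc1)c1ccccc1.[Br-] | intermediate
26 | ethyl (2E,4E,6E,8E)-4,9-dimethyl-10-(triphenyl-λ5-phosphanylidene)deca-2,4,6,8-tetraenoate | CCOC(=O)/C=C/C(C)=C/C=C/C=C(C)/C=P(c1ccccc1)(c1ccccc1)c1ccccc1 | intermediate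
27 | ethyl (2E,4E,6E,8E,10E,12E,14E)-4,9,13-trimethyl-15-{(1R,2R)-2,6,6-trimethyl-1,2-bis[(triethylsilyl)oxy]cyclohexyl}pentadeca-2,4,6,8,10,12,14-heptaenoate | CCOC(=O)/C=C/C(C)=C/C=C/C=C(C)/C=C/C=C(C)/C=C/[C@@]1(O[Si](CC)(CC)CC)C(C)(C)CCC[C@@]1(C)O[Si](CC)(CC)CC | intermediate
28 | ethyl (2E,4E,6E,8E,10E,12E,14E)-15-[(1R,2R)-1,2-dihydroxy-2,6,6-trimethylcyclohexyl]-4,9,13-trimethylpentadeca-2,4,6,8,10,12,14-heptaenoate | CCOC(=O)/C=C/C(C)=C/C=C/C=C(C)/C=C/C=C(C)/C=C/[C@@]1(O)C(C)(C)CCC[C@@]1(C)O | intermediate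
29 | (2E,4E,6E,8E,10E,12E,14E)-15-[(1R,2R)-1,2-dihydroxy-2,6,6-trimethylcyclohexyl]-4,9,13-trimethylpentadeca-2,4,6,8,10,12,14-heptaenoic acid (CNP0107805.1; the 5R,6R trans-diol) | CC(/C=C/C=C(C)/C=C/[C@@]1(O)C(C)(C)CCC[C@@]1(C)O)=C\C=C\C=C(C)\C=C\C(=O)O | target

**Step count and risks**

Total step count: 17. Longest linear sequence: 14 steps (steps 1–11 and 15–17; steps 12–14 form the C12 side branch).

Steps most likely to fail:

1. Step 6 (key step). What may go wrong: elimination of the C5 silyloxy group from the lactone enolate before it is silylated (E1cB), or stalling of the [3,3] shift. The shift must join two fully substituted carbons through a boat transition state that carries allylic strain between C4 and the (Z)-methyl group of the alkene and a methyl/methyl contact between C5 and C1. Fallback (the C6 oxygen is put in after the ring closure, so that the migrating enolate carbon is only trisubstituted): it sets out from 7, whose tertiary hydroxyl is silylated (Et3SiOTf, 2,6-lutidine) to (4R,6S)-4-methyl-6-(2-methylprop-1-en-1-yl)-4-[(triethylsilyl)oxy]tetrahydro-2H-pyran-2-one F1. Enolization with in situ silylation (LiN(iPr)2, Me3SiCl) should give (2S,4R)-4-methyl-2-(2-methylprop-1-en-1-yl)-4-[(triethylsilyl)oxy]-6-[(trimethylsilyl)oxy]-3,4-dihydro-2H-pyran F2, which on heating should rearrange to trimethylsilyl (1S,6R)-2,2,6-trimethyl-6-[(triethylsilyl)oxy]cyclohex-3-ene-1-carboxylate F3 and on aqueous work-up give (1S,6R)-2,2,6-trimethyl-6-[(triethylsilyl)oxy]cyclohex-3-ene-1-carboxylic acid F4. MeI/K2CO3 gives methyl (1S,6R)-2,2,6-trimethyl-6-[(triethylsilyl)oxy]cyclohex-3-ene-1-carboxylate F5. KN(SiMe3)2 followed by 2-(phenylsulfonyl)-3-phenyloxaziridine should hydroxylate the ester enolate on the face anti to the C5 silyloxy group and give methyl (1R,6R)-1-hydroxy-2,2,6-trimethyl-6-[(triethylsilyl)oxy]cyclohex-3-ene-1-carboxylate F6. Silylation with Et3SiOTf/2,6-lutidine brings the sequence back to 13.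

2. Step 10. What may go wrong: slow or reversible addition of the phosphonate carbanion to an aldehyde carbon attached to a fully substituted carbon that is itself flanked by two more, migration of the triethylsilyl group from O6 to the newly formed alkoxide, and partial loss of the 2E geometry. Fallback (C7=C8 is made by a one-carbon iodo-olefination and C8–C9 by cross-coupling): it sets out from 15. Takai olefination (CHI3, CrCl2, THF) should give (1R,2R)-1-[(E)-2-iodoethenyl]-2,6,6-trimethyl-1,2-bis[(triethylsilyl)oxy]cyclohexane F7. Stille coupling with (2E)-3-(tributylstannyl)but-2-en-1-ol (Pd(PPh3)4, CuI, DMF) should give (2E,4E)-3-methyl-5-{(1R,2R)-2,6,6-trimethyl-1,2-bis[(triethylsilyl)oxy]cyclohexyl}penta-2,4-dien-1-ol F8. Oxidation with MnO2 returns to 19.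

3. Step 2. What may go wrong: insufficient enantiofacial discrimination for the β,β-disubstituted enal, and incomplete ring closure if part of the aldol adduct forms with 2E geometry. Fallback (stoichiometric boron aldol, then ring closure by olefination): it sets out from 3. Aldol addition of the diisopinocampheylboron enolate of acetone (the Ipc2BCl antipode that leads to the 4S adduct, Et3N, then 3, oxidative work-up) should give (4S)-4-hydroxy-6-methylhept-5-en-2-one F9. Esterification with 2-(diethoxyphosphoryl)acetic acid (DCC, DMAP) gives (4S)-6-methyl-2-oxohept-5-en-4-yl 2-(diethoxyphosphoryl)acetate F10. An intramolecular Horner–Wadsworth–Emmons reaction (LiCl, DBU, MeCN) closes the unsaturated lactone and returns to 5.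

Further compounds

F1 | step 6 | (4R,6S)-4-methyl-6-(2-methylprop-1-en-1-yl)-4-[(triethylsilyl)oxy]tetrahydro-2H-pyran-2-one | O=C1C[C@](C)(O[Si](CC)(CC)CC)C[C@@H](C=C(C)C)O1
F2 | step 6 | (2S,4R)-4-methyl-2-(2-methylprop-1-en-1-yl)-4-[(triethylsilyl)oxy]-6-[(trimethylsilyl)oxy]-3,4-dihydro-2H-pyran | C[Si](C)(C)OC1=C[C@](C)(O[Si](CC)(CC)CC)C[C@@H](C=C(C)C)O1
F3 | step 6 | trimethylsilyl (1S,6R)-2,2,6-trimethyl-6-[(triethylsilyl)oxy]cyclohex-3-ene-1-carboxylate | C[Si](C)(C)OC(=O)[C@H]1C(C)(C)C=CC[C@@]1(C)O[Si](CC)(CC)CC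
F4 | step 6 | (1S,6R)-2,2,6-trimethyl-6-[(triethylsilyl)oxy]cyclohex-3-ene-1-carboxylic acid | OC(=O)[C@H]1C(C)(C)C=CC[C@@]1(C)O[Si](CC)(CC)CC
F5 | step 6 | methyl (1S,6R)-2,2,6-trimethyl-6-[(triethylsilyl)oxy]cyclohex-3-ene-1-carboxylate | COC(=O)[C@H]1C(C)(C)C=CC[C@@]1(C)O[Si](CC)(CC)CC
F6 | step 6 | methyl (1R,6R)-1-hydroxy-2,2,6-trimethyl-6-[(triethylsilyl)oxy]cyclohex-3-ene-1-carboxylate | COC(=O)[C@@]1(O)C(C)(C)C=CC[C@@]1(C)O[Si](CC)(CC)CC
F7 | step 10 | (1R,2R)-1-[(E)-2-iodoethenyl]-2,6,6-trimethyl-1,2-bis[(triethylsilyl)oxy]cyclohexane | I/C=C/[C@@]1(O[Si](CC)(CC)CC)C(C)(C)CCC[C@@]1(C)O[Si](CC)(CC)CC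
F8 | step 10 | (2E,4E)-3-methyl-5-{(1R,2R)-2,6,6-trimethyl-1,2-bis[(triethylsilyl)oxy]cyclohexyl}penta-2,4-dien-1-ol | OC/C=C(C)/C=C/[C@@]1(O[Si](CC)(CC)CC)C(C)(C)CCC[C@@]1(C)O[Si](CC)(CC)CC
F9 | step 2 | (4S)-4-hydroxy-6-methylhept-5-en-2-one | CC(=O)C[C@H](O)C=C(C)C
F10 | step 2 | (4S)-6-methyl-2-oxohept-5-en-4-yl 2-(diethoxyphosphoryl)acetate | CCOP(=O)(CC(=O)O[C@@H](CC(C)=O)C=C(C)C)OCC
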